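The rate constants of the steps are unknown here, but a count of reagent brackets the double product without them.

| setting | beta | south-east | north-west |
|---|---|---|---|
| starting material | 0.30 M | 0.30 M | 0.30 M |
| reagent | 0.30 M | 0.280 M | 0.370 M |
| remark | run made earlier |  |  |
| time |  | 2.0 min | 2.0 min |

beta run (percent of the starting material charged)

| time / s | starting material / % | other mono adduct / % | double product / % | first product / % |
|---|---|---|---|---|
| 30.0 | 29.6 | 19.2 | 26.3 | 12.4 |
| 60.0 | 17.9 | 17.2 | 32.7 | 9.4 |
| 90.0 | 18.3 | 17.0 | 35.5 | 11.6 |
| 120 | 16.2 | 19.3 | 34.6 | 10.5 |

(readings scatter by 1 percentage point)

- the numbers in the tables scatter by 1 percentage point (one standard deviation)
- steps under discussion: starting material + reagent -> first product; starting material + reagent -> other mono adduct; reagent + first product -> double product; reagent + other mono adduct -> double product; starting material <-> dormant form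
- a reading of starting material is of its free form alone

* which of these there is most of at the end, counted by the starting material in it, south-east (starting material / double product / other mono adduct / first product)
* which of these there is most of at the end, counted by the starting material in it, north-west (starting material / double product / other mono adduct / first product)
* how much there is at the end of the one of these that leads, in percent of the starting material charged: south-east
* how much there is at the end of the one of these that leads, in percent of the starting material charged: north-west

Every step that adds reagent has [reagent] in its rate, so those steps fade as [reagent] falls. Each mono adduct holds one reagent and the double product two. South-east has a reagent budget of 93.3 %, the reagent charged as a percentage of the starting material charged. North-west has 123 % and beta had 100 %.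

In beta's last two readings the mono adducts together average 29.2 % and the double product 35.1 %. Monos plus twice double then come to 99.4 %, so within the scatter reagent is the limiting reagent of beta.

A change in budget moves the double product by 0.5 point per point if the monos stay at beta's level, and by one point per point if it acts on the mono-to-double step:

south-east: from 28.4 % to 32.1 %

north-west: from 47.1 % to 58.4 %

The north-west bracket assumes its reagent is used by the asked time. Both lower ends stand higher than 19.3 %, the highest late beta reading of a rival, so the double product should lead.

The forecast names double product at 30 % in south-east and double product at 51 % in north-west, inside both brackets, reading beta with the words “so beta stops because reagent runs out”.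

The flask gives double product at 31.8 % in south-east and double product at 48.9 % in north-west, each inside its bracket.

    starting material + reagent → first product (k = 0.110 M⁻¹ s⁻¹)
    starting material + reagent → other mono adduct (k = 0.140 M⁻¹ s⁻¹)
    reagent + first product → double product (k = 0.320 M⁻¹ s⁻¹)
    reagent + other mono adduct → double product (k = 0.230 M⁻¹ s⁻¹)
    starting material ⇌ dormant form (K = 1.10, k = 0.0130 s⁻¹)

In south-east the half-life of starting material by the step to first product grows from 0.62 min at 0.116 min to 78 min at 2.00 min, far longer than the time asked, with 0.478 % of the reagent free, and the double product stands at 32.1 % after 20.0 min. With beta's monos the budget of 93.3 % gave 32.1 % for south-east, and a flask like south-east charged with 0.51 M of starting material has a budget of 54.9 %, which gives 12.9 % with the same monos, where that flask holds 12.8 %.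

Readings and results were computed from invented constants, noise included.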